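**Assumption:** the target SMILES has no stereocentre and no stereogenic double bond, so the compound is achiral; "single enantiomer" is taken to mean this one constitution, and no stereocentre has to be set.

**Retrosynthetic overview**
1. Target 13 ⇐ bis-silyl ether 12 by global desilylation.
2. 12 ⇐ 8-prenylchromone 7 + phenol 8: C2–O bond by a new formal dehydrogenative C2–H aryloxylation through a 4-silyloxybenzopyrylium ion, then DDQ.
3. 7 ⇐ 5-O-prenyl ether 4: C8–C bond by para-Claisen–Cope rearrangement.
4. 4 ⇐ 5-hydroxy-7-methoxychromone 3 (O-prenylation) ⇐ symmetrical acetophenone 1 + one-carbon amide acetal.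
5. Ring order: ring A is bought in 1; the pyranone ring is the only ring formed (step 1); the phenoxy ring is bought in 8 and attached in step 4.

**Step 1**
Reactants: 1 1-(2,6-dihydroxy-4-methoxyphenyl)ethan-1-one
Product: 3 5-hydroxy-7-methoxy-4H-chromen-4-one, via enaminone 2 (not isolated)
Conditions: Me2NCH(OMe)2 (2.5 equiv), toluene, 95 °C; then AcOH, 100 °C
Reagents that add atoms: N,N-dimethylformamide dimethyl acetal, COC(OC)N(C)C
Why: Enaminone chromone synthesis: the methyl ketone condenses with the amide acetal to the (E)-enaminone, then one of the two equivalent ortho hydroxyls adds in conjugate fashion and dimethylamine is lost; the symmetry of 1 removes any regiochemical question and no stereocentre is formed.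

**Step 2**
Reactants: 3 5-hydroxy-7-methoxy-4H-chromen-4-one
Product: 4 7-methoxy-5-[(3-methylbut-2-en-1-yl)oxy]-4H-chromen-4-one
Conditions: prenyl bromide (1.5 equiv), K2CO3 (2.0 equiv), acetone, reflux
Reagents that add atoms: 1-bromo-3-methylbut-2-ene (prenyl bromide), CC(C)=CCBr
Why: Williamson ether synthesis: the only hydroxyl, the hydrogen-bonded 5-OH, is O-alkylated by the reactive allylic bromide under carbonate; no stereocentre.

**Step 3**
Reactants: 4 7-methoxy-5-[(3-methylbut-2-en-1-yl)oxy]-4H-chromen-4-one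
Product: 7 5-hydroxy-7-methoxy-8-(3-methylbut-2-en-1-yl)-4H-chromen-4-one, via Claisen dienone 5 (not isolated), via Cope dienone 6 (not isolated)
Conditions: Eu(fod)3 (10 mol %; fod = 6,6,7,7,8,8,8-heptafluoro-2,2-dimethyloctane-3,5-dionate), NaHCO3, PhCl, 85 °C
Reagents that add atoms: none
Why: Para-Claisen–Cope rearrangement: lanthanide chelation in the O5/C4 carbonyl pocket accelerates the aromatic Claisen shift to C6, a Cope shift then moves the 1,1-dimethylallyl unit to C8 (para to O5) with re-inversion to the normal prenyl group, and tautomerisation restores the phenol; the transient sp3 centres of 5 and 6 are racemic and are lost.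

**Step 4**
Reactants: 7 5-hydroxy-7-methoxy-8-(3-methylbut-2-en-1-yl)-4H-chromen-4-one; 8 4-[(tert-butyldimethylsilyl)oxy]phenol
Product: 12 5-[(tert-butyldimethylsilyl)oxy]-2-{4-[(tert-butyldimethylsilyl)oxy]phenoxy}-7-methoxy-8-(3-methylbut-2-en-1-yl)-4H-chromen-4-one, via silyl ether 9 (not isolated), via benzopyrylium triflate 10 (not isolated), via acetal 11 (not isolated)
Conditions: TBSOTf (2.1 equiv), 2,6-lutidine (2.5 equiv), CH2Cl2, −78 °C to rt; then 8 (1.2 equiv), −78 to −30 °C; then DDQ (1.2 equiv), −78 to 0 °C; aq. NaHCO3 quench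
Reagents that add atoms: tert-butyldimethylsilyl trifluoromethanesulfonate (TBSOTf), CC(C)(C)[Si](C)(C)OS(=O)(=O)C(F)(F)F
Why: Proposed new method: a one-pot formal dehydrogenative C2–H aryloxylation of a chromone (oxidative nucleophilic substitution of hydrogen), in which silylation of O5 and of the C4 carbonyl turns 7 into the 4,5-bis(silyloxy)benzopyrylium triflate 10, whose unsubstituted C2 is the most electrophilic site; the phenol oxygen of 8, assisted by the hindered base, adds there to give the neutral mixed acetal 11, which is held as a silyl enol ether so it cannot revert by simple beta-elimination (its C2 centre is racemic and transient); DDQ then abstracts the C2 hydride, which is allylic to the enol ether and flanked by two oxygens, to give a 2-aryloxy-4-silyloxybenzopyrylium ion that loses its labile O4 silyl group on bicarbonate quench, leaving the C2–OAr bond and the C2=C3 double bond of 12; the closest known reaction types are the addition of silyl enol ethers and other carbon nucleophiles to 4-silyloxybenzopyrylium triflates, and the DDQ dehydrogenation of silyl enol ethers to enones and of 2H-chromenes to benzopyrylium ions, whereas an oxygen nucleophile followed by this oxidation has not been shown.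

**Step 5**
Reactants: 12 5-[(tert-butyldimethylsilyl)oxy]-2-{4-[(tert-butyldimethylsilyl)oxy]phenoxy}-7-methoxy-8-(3-methylbut-2-en-1-yl)-4H-chromen-4-one
Product: 13 5-hydroxy-2-(4-hydroxyphenoxy)-7-methoxy-8-(3-methylbut-2-en-1-yl)-4H-chromen-4-one
Conditions: TBAF (2.5 equiv), AcOH (2.5 equiv), THF, 0 °C
Reagents that add atoms: none
Why: Fluoride-driven cleavage of both aryl silyl ethers (strong Si–F bond), buffered by acetic acid so that no free phenoxide attacks C2 of the aryloxychromone; the prenyl alkene and the methyl ether are inert and no stereocentre is involved.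

**Compound list**
1 | 1-(2,6-dihydroxy-4-methoxyphenyl)ethan-1-one | CC(=O)c1c(O)cc(OC)cc1O | starting material
2 | (E)-1-(2,6-dihydroxy-4-methoxyphenyl)-3-(dimethylamino)prop-2-en-1-one | CN(C)/C=C/C(=O)c1c(O)cc(OC)cc1O | intermediate
3 | 5-hydroxy-7-methoxy-4H-chromen-4-one | COc1cc(O)c2c(=O)ccoc2c1 | intermediate
4 | 7-methoxy-5-[(3-methylbut-2-en-1-yl)oxy]-4H-chromen-4-one | COc1cc(OCC=C(C)C)c2c(=O)ccoc2c1 | intermediate
5 | 7-methoxy-6-(2-methylbut-3-en-2-yl)-6H-chromene-4,5-dione (Claisen dienone, racemic) | COC1=CC2=C(C(=O)C1C(C)(C)C=C)C(=O)C=CO2 | intermediate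
6 | 7-methoxy-8-(3-methylbut-2-en-1-yl)-8H-chromene-4,5-dione (Cope dienone, racemic) | COC1=CC(=O)C2=C(OC=CC2=O)C1CC=C(C)C | intermediate
7 | 5-hydroxy-7-methoxy-8-(3-methylbut-2-en-1-yl)-4H-chromen-4-one | COc1cc(O)c2c(=O)ccoc2c1CC=C(C)C | intermediate
8 | 4-[(tert-butyldimethylsilyl)oxy]phenol | CC(C)(C)[Si](C)(C)Oc1ccc(O)cc1 | starting material
9 | 5-[(tert-butyldimethylsilyl)oxy]-7-methoxy-8-(3-methylbut-2-en-1-yl)-4H-chromen-4-one | COc1cc(O[Si](C)(C)C(C)(C)C)c2c(=O)ccoc2c1CC=C(C)C | intermediate
10 | 4,5-bis[(tert-butyldimethylsilyl)oxy]-7-methoxy-8-(3-methylbut-2-en-1-yl)chromenylium trifluoromethanesulfonate | COc1cc(O[Si](C)(C)C(C)(C)C)c2c(O[Si](C)(C)C(C)(C)C)cc[o+]c2c1CC=C(C)C.[O-]S(=O)(=O)C(F)(F)F | intermediate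
11 | 2-{4-[(tert-butyldimethylsilyl)oxy]phenoxy}-4,5-bis[(tert-butyldimethylsilyl)oxy]-7-methoxy-8-(3-methylbut-2-en-1-yl)-2H-chromene (racemic at C2) | COc1cc(O[Si](C)(C)C(C)(C)C)c2C(O[Si](C)(C)C(C)(C)C)=CC(Oc3ccc(O[Si](C)(C)C(C)(C)C)cc3)Oc2c1CC=C(C)C | intermediate
12 | 5-[(tert-butyldimethylsilyl)oxy]-2-{4-[(tert-butyldimethylsilyl)oxy]phenoxy}-7-methoxy-8-(3-methylbut-2-en-1-yl)-4H-chromen-4-one | COc1cc(O[Si](C)(C)C(C)(C)C)c2c(=O)cc(Oc3ccc(O[Si](C)(C)C(C)(C)C)cc3)oc2c1CC=C(C)C | intermediate
13 | 5-hydroxy-2-(4-hydroxyphenoxy)-7-methoxy-8-(3-methylbut-2-en-1-yl)-4H-chromen-4-one (7-O-methylepimedonin G) | COc1cc(O)c2c(=O)cc(Oc3ccc(O)cc3)oc2c1CC=C(C)C | target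

**Totals and risks**
Total step count: 5. Longest linear sequence: 5 steps (1 → 3 → 4 → 7 → 12 → 13).

Most likely to fail, first: step 4, the proposed new reaction. The phenol may take a silyl group from 10 instead of attacking C2, it may react through carbon, DDQ may oxidise excess phenol, or water may attack C2 instead of silicon on quench. The fallback uses known chemistry, sets out from 7 and comes back at 12. The 5-OH is silylated alone (TBSOTf 1.05 equiv, 2,6-lutidine, CH2Cl2, 0 °C) and 9 is isolated. C2 is then zincated selectively with TMP2Zn·2MgCl2·2LiCl (TMP = 2,2,6,6-tetramethylpiperidide; THF, −30 °C) and the zinc species is quenched with I2 to give 5-[(tert-butyldimethylsilyl)oxy]-2-iodo-7-methoxy-8-(3-methylbut-2-en-1-yl)-4H-chromen-4-one F1. Addition–elimination of phenol 8 at C2 (K2CO3, acetone, rt) then displaces iodide and gives 12.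

Second: step 3. The rearrangement may stop at the C6 ortho product (6-(1,1-dimethylallyl) isomer) or lose the prenyl group back to 3. The fallback replaces the sigmatropic route by halogenation and cross-coupling; it sets out from 3 and comes back at 7, bypassing 4. The 5-OH is protected (chloromethyl methyl ether, iPr2NEt, CH2Cl2) as 7-methoxy-5-(methoxymethoxy)-4H-chromen-4-one F2. Iodination at C8, the ring A position between the ring oxygen and the methoxy group (N-iodosuccinimide, DMF, rt), gives 8-iodo-7-methoxy-5-(methoxymethoxy)-4H-chromen-4-one F3. Stille coupling with tributyl(3-methylbut-2-en-1-yl)stannane (Pd(PPh3)4, DMF, 90 °C) gives 7-methoxy-5-(methoxymethoxy)-8-(3-methylbut-2-en-1-yl)-4H-chromen-4-one F4, and mild acid (cat. HCl, MeOH, 40 °C) removes the acetal to give 7.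

Third: step 1. The amide acetal can O-methylate the free phenols, and cyclisation of the enaminone may be incomplete. The fallback builds C2 by Claisen formylation instead; it sets out from 1 and comes back at 3. Ethyl formate and NaH (THF, 0 °C to rt), then acidic work-up, give the cyclic hemiacetal 2,5-dihydroxy-7-methoxychroman-4-one F5 (racemic), which is dehydrated (cat. H2SO4, AcOH, 60 °C) to 3.

**Further compounds**
F1 | step 4 | 5-[(tert-butyldimethylsilyl)oxy]-2-iodo-7-methoxy-8-(3-methylbut-2-en-1-yl)-4H-chromen-4-one | COc1cc(O[Si](C)(C)C(C)(C)C)c2c(=O)cc(I)oc2c1CC=C(C)C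
F2 | step 3 | 7-methoxy-5-(methoxymethoxy)-4H-chromen-4-one | COCOc1cc(OC)cc2occc(=O)c12
F3 | step 3 | 8-iodo-7-methoxy-5-(methoxymethoxy)-4H-chromen-4-one | COCOc1cc(OC)c(I)c2occc(=O)c12
F4 | step 3 | 7-methoxy-5-(methoxymethoxy)-8-(3-methylbut-2-en-1-yl)-4H-chromen-4-one | COCOc1cc(OC)c(CC=C(C)C)c2occc(=O)c12
F5 | step 1 | 2,5-dihydroxy-7-methoxychroman-4-one (racemic) | COc1cc(O)c2C(=O)CC(O)Oc2c1
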